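Stenine numbering: pyrrole N4/C3/C2/C1/C9a, azepane C5–C9, carbocycle B (C9, C10, C11, C12, C1, C9a), lactone D (O, C11–C14). The route rests on disconnecting C10–C11 of ring B. The precursor is a pyrrolo[1,2-a]azepine whose C1 carries an intact 3-methylbutenolide (C11–C14) and whose C9 stereocentre carries an (E)-allylic carbonate. Zerovalent palladium ionises the carbonate; the methoxide set free deprotonates the butenolide, and its γ-carbon C11 attacks allyl terminus C10. This one operation closes ring B and sets C10 and C11, exploiting the γ-acidity of the butenolide attached to pyrrole C1. One hydrogenation then sets C12 and C13 and makes the ethyl group.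

Key step: step 9

Remark (numbering): the side-chain lactone atoms are C18 (O-bearing), C19, C20 (CH3-bearing) and C21 (C=O).
Assumption: the (S,S,Sa) phosphoramidite gives 9R in step 3; if the sense of induction is opposite, its antipode is used with no other change.
Assumption: (3S)-4-methoxy-3-methyl-4-oxobutanoic acid 7 (the 1-methyl ester of (S)-methylsuccinic acid) and 4-hydroxy-3-methylfuran-2(5H)-one 11 are catalogue compounds.

Step 1
Reactants: 1 pyrrole; 2 6-bromohex-1-ene
Product: 3 1-(hex-5-en-1-yl)-1H-pyrrole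
Conditions: KOH (powdered), DMSO, 20 °C
Reagents that add atoms: 6-bromohex-1-ene (2), C=CCCCCBr
Why: The pyrrolide anion in DMSO should be alkylated at nitrogen by the primary bromide (SN2 N-alkylation).

Step 2
Reactants: 3 1-(hex-5-en-1-yl)-1H-pyrrole; 4 allyl methyl carbonate
Product: 5 methyl (2E)-7-(1H-pyrrol-1-yl)hept-2-en-1-yl carbonate
Conditions: second-generation Grubbs catalyst (3 mol %), 4 (4 equiv), CH2Cl2, 40 °C
Reagents that add atoms: allyl methyl carbonate (4), C=CCOC(=O)OC
Why: Olefin cross-metathesis of two terminal alkenes, driven by loss of ethene and the excess of 4, should give mainly the E allylic carbonate.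

Step 3
Reactants: 5 methyl (2E)-7-(1H-pyrrol-1-yl)hept-2-en-1-yl carbonate
Product: 6 (9R)-9-ethenyl-6,7,8,9-tetrahydro-5H-pyrrolo[1,2-a]azepine
Conditions: [Ir(cod)Cl]2 (2 mol %), (S,S,Sa)-N,N-bis(1-phenylethyl)dinaphtho[2,1-d:1',2'-f][1,3,2]dioxaphosphepin-4-amine (4 mol %, preactivated with n-PrNH2), THF, 0.02 M, 50 °C
Reagents that add atoms: none
Why: Iridium-catalysed asymmetric allylic substitution in the intramolecular Friedel–Crafts mode: the pyrrole α-carbon attacks the substituted allyl terminus (the branched selectivity typical of iridium), which closes the seven-membered ring and lets the ligand set C9.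

Step 4
Reactants: 6 (9R)-9-ethenyl-6,7,8,9-tetrahydro-5H-pyrrolo[1,2-a]azepine; 7 (3S)-4-methoxy-3-methyl-4-oxobutanoic acid
Product: 9 methyl (2S)-4-[(9R)-9-ethenyl-6,7,8,9-tetrahydro-5H-pyrrolo[1,2-a]azepin-3-yl]-2-methyl-4-oxobutanoate, via acid chloride 8 (not isolated)
Conditions: 7, (COCl)2, DMF (cat.), CH2Cl2, 0 to 20 °C, evaporate; then 6, DBN (15 mol %), toluene, 80 °C
Reagents that add atoms: (3S)-4-methoxy-3-methyl-4-oxobutanoic acid (7), OC(=O)C[C@H](C)C(=O)OC
Why: Friedel–Crafts acylation of the 1,2-dialkylpyrrole at its only free α-position C3 with DBN as acyl-transfer catalyst; the C20 stereocentre is not α to the reacting carbonyl and should be untouched.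

Step 5
Reactants: 9 methyl (2S)-4-[(9R)-9-ethenyl-6,7,8,9-tetrahydro-5H-pyrrolo[1,2-a]azepin-3-yl]-2-methyl-4-oxobutanoate
Product: 10 methyl (2S)-4-[(9R)-1-bromo-9-ethenyl-6,7,8,9-tetrahydro-5H-pyrrolo[1,2-a]azepin-3-yl]-2-methyl-4-oxobutanoate
Conditions: NBS (1.0 equiv), THF, −78 to 0 °C, dark
Reagents that add atoms: N-bromosuccinimide, O=C1CCC(=O)N1Br
Why: Electrophilic bromination of a 2-acylpyrrole goes to the β-position remote from the acyl group, here C1, which is also activated by the alkylated C9a next to it.

Step 6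
Reactants: 11 4-hydroxy-3-methylfuran-2(5H)-one (3-methyltetronic acid)
Product: 12 4-bromo-3-methylfuran-2(5H)-one
Conditions: (COBr)2, DMF (cat.), CH2Cl2, 0 to 20 °C
Reagents that add atoms: oxalyl bromide, O=C(Br)C(=O)Br
Why: Vilsmeier-type activation of the vinylogous acid followed by addition–elimination of bromide should give the vinylogous acyl bromide.

Step 7
Reactants: 10 the C1 bromide; 12 4-bromo-3-methylfuran-2(5H)-one
Product: 14 methyl (2S)-4-[(9R)-9-ethenyl-1-(4-methyl-5-oxo-2,5-dihydrofuran-3-yl)-6,7,8,9-tetrahydro-5H-pyrrolo[1,2-a]azepin-3-yl]-2-methyl-4-oxobutanoate, via pinacol boronate 13 (not isolated)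
Conditions: B2pin2, PdCl2(dppf) (5 mol %), KOAc, 1,4-dioxane, 90 °C; then 12, K3PO4, H2O (5 equiv), 70 °C
Reagents that add atoms: 4-bromo-3-methylfuran-2(5H)-one (12), CC1=C(Br)COC1=O
Why: Miyaura borylation followed in the same flask by Suzuki–Miyaura coupling; the vinylogous acyl bromide 12 is a fast partner for oxidative addition, and the ester, ketone and vinyl group should be inert.

Step 8
Reactants: 14 the C1 butenolide; 4 allyl methyl carbonate
Product: 15 methyl (2S)-4-[(9R)-9-[(1E)-3-(methoxycarbonyloxy)prop-1-en-1-yl]-1-(4-methyl-5-oxo-2,5-dihydrofuran-3-yl)-6,7,8,9-tetrahydro-5H-pyrrolo[1,2-a]azepin-3-yl]-2-methyl-4-oxobutanoate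
Conditions: second-generation Hoveyda–Grubbs catalyst (5 mol %), 4 (5 equiv), 1,4-benzoquinone (10 mol %), CH2Cl2, 40 °C
Reagents that add atoms: allyl methyl carbonate (4), C=CCOC(=O)OC
Why: Cross-metathesis of the C9 vinyl group with excess 4 should give the E allylic carbonate; the tetrasubstituted butenolide alkene is inert to the ruthenium carbene, and benzoquinone suppresses hydride-mediated double-bond migration, so C9 is preserved.

Step 9
Reactants: 15 the allylic carbonate
Product: 16 tetracyclic vinyl butenolide keto ester (9R,10R,11S,20S): ring B closed, ethenyl at C10, lactone D unsaturated at C12=C13, C3 carrying C(=O)CH2CH(CH3)CO2CH3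
Conditions: Pd(PPh3)4 (5 mol %), THF, 0.01 M, 40 °C, no added base
Reagents that add atoms: none
Why: Zerovalent palladium ionises the allylic carbonate to the syn η3-allyl complex, and the methoxide released with CO2 deprotonates the γ-CH2 (C11) of the butenolide, so the soft 2-oxidofuran and the electrophile arise together under neutral conditions; outer-sphere attack of C11 on the proximal allyl terminus C10 forms the bond and returns the catalyst. The closest known reaction is the intramolecular Tsuji–Trost allylation, here with a vinylogous (γ-selective) lactone dienolate. Ring B closes in a 6-exo mode, the two remaining allyl carbons becoming the exocyclic vinyl group, in preference to 8-endo attack at the distal terminus. C10 is controlled by C9: the allyl unit should react through the conformer with H9 in the allyl plane (least allylic strain), and the tether forces attack on the face anti to C8, which places vinyl trans to C8. C11 follows from a chair-like transition state with the allylpalladium unit equatorial and the C11–O bond held in the furanolate plane, which places vinyl trans to O; the product is still γ-acidic and can equilibrate towards this all-equatorial isomer. The step needs γ- over α-C-alkylation and C- over O-alkylation: the α-carbon C13 is blocked by its methyl group (attack there would build a quaternary centre), and O-attack would need an eight-membered ring.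

Step 10
Reactants: 16 the tetracyclic vinyl butenolide
Product: 17 tetracyclic ethyl lactone keto ester (9R,10R,11S,12R,13R,20S): as 16 with ethyl at C10 and a saturated cis-fused lactone D in which H11, H12 and H13 are all cis
Conditions: H2 (50 bar), Rh/Al2O3 (5 % Rh), EtOAc, 20 °C
Reagents that add atoms: none
Why: Heterogeneous syn-hydrogenation should saturate the vinyl group and add H2 to the tetrasubstituted butenolide from the face of H11 (opposite the C10 flap of ring B), giving the cis-fused lactone with the C13 methyl on the concave face; the acylpyrrole is a vinylogous amide and should resist reduction.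

Step 11
Reactants: 17 the keto ester
Product: 19 target CNP0232452.4 (9R,10R,11S,12R,13R,18R,20S), with a (2R,4S)-4-methyl-5-oxooxolan-2-yl group at C3, via hydroxy ester 18 (not isolated)
Conditions: (S)-2-methyl-CBS-oxazaborolidine (0.3 equiv), catecholborane (1.5 equiv), toluene, −78 to −40 °C; aqueous NaHCO3 work-up; then 2-hydroxypyridine (10 mol %), toluene, 60 °C
Reagents that add atoms: none
Why: Corey–Bakshi–Shibata reduction with the pyrrolyl group as the large substituent should give the 18R carbinol, and the γ-hydroxy ester then lactonises under neutral bifunctional catalysis, so that neither the labile pyrrolylic C18–O bond nor the epimerisable C13 meets acid or base.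

Compound list
1 | pyrrole | c1cc[nH]c1 | starting material
2 | 6-bromohex-1-ene | C=CCCCCBr | starting material
3 | 1-(hex-5-en-1-yl)-1H-pyrrole | C=CCCCCn1cccc1 | intermediate
4 | allyl methyl carbonate | C=CCOC(=O)OC | starting material
5 | methyl (2E)-7-(1H-pyrrol-1-yl)hept-2-en-1-yl carbonate | COC(=O)OC/C=C/CCCCn1cccc1 | intermediate
6 | (9R)-9-ethenyl-6,7,8,9-tetrahydro-5H-pyrrolo[1,2-a]azepine | C=C[C@H]1CCCCn2cccc21 | intermediate
7 | (3S)-4-methoxy-3-methyl-4-oxobutanoic acid | OC(=O)C[C@H](C)C(=O)OC | starting material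
8 | methyl (2S)-4-chloro-2-methyl-4-oxobutanoate | ClC(=O)C[C@H](C)C(=O)OC | intermediate (not isolated)
9 | methyl (2S)-4-[(9R)-9-ethenyl-6,7,8,9-tetrahydro-5H-pyrrolo[1,2-a]azepin-3-yl]-2-methyl-4-oxobutanoate | C=C[C@H]1CCCCn2c(C(=O)C[C@H](C)C(=O)OC)ccc21 | intermediate
10 | methyl (2S)-4-[(9R)-1-bromo-9-ethenyl-6,7,8,9-tetrahydro-5H-pyrrolo[1,2-a]azepin-3-yl]-2-methyl-4-oxobutanoate | C=C[C@H]1CCCCn2c(C(=O)C[C@H](C)C(=O)OC)cc(Br)c21 | intermediate
11 | 4-hydroxy-3-methylfuran-2(5H)-one | CC1=C(O)COC1=O | starting material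
12 | 4-bromo-3-methylfuran-2(5H)-one | CC1=C(Br)COC1=O | intermediate
13 | methyl (2S)-4-[(9R)-9-ethenyl-1-(4,4,5,5-tetramethyl-1,3,2-dioxaborolan-2-yl)-6,7,8,9-tetrahydro-5H-pyrrolo[1,2-a]azepin-3-yl]-2-methyl-4-oxobutanoate | C=C[C@H]1CCCCn2c(C(=O)C[C@H](C)C(=O)OC)cc(B3OC(C)(C)C(C)(C)O3)c21 | intermediate (not isolated)
14 | methyl (2S)-4-[(9R)-9-ethenyl-1-(4-methyl-5-oxo-2,5-dihydrofuran-3-yl)-6,7,8,9-tetrahydro-5H-pyrrolo[1,2-a]azepin-3-yl]-2-methyl-4-oxobutanoate | C=C[C@H]1CCCCn2c(C(=O)C[C@H](C)C(=O)OC)cc(C3=C(C)C(=O)OC3)c21 | intermediate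
15 | methyl (2S)-4-[(9R)-9-[(1E)-3-(methoxycarbonyloxy)prop-1-en-1-yl]-1-(4-methyl-5-oxo-2,5-dihydrofuran-3-yl)-6,7,8,9-tetrahydro-5H-pyrrolo[1,2-a]azepin-3-yl]-2-methyl-4-oxobutanoate | COC(=O)OC/C=C/[C@H]1CCCCn2c(C(=O)C[C@H](C)C(=O)OC)cc(C3=C(C)C(=O)OC3)c21 | intermediate
16 | tetracyclic vinyl butenolide keto ester (9R,10R,11S,20S) | C=C[C@H]1[C@@H]2OC(=O)C(C)=C2c2cc(C(=O)C[C@H](C)C(=O)OC)n3c2[C@@H]1CCCC3 | intermediate
17 | tetracyclic ethyl lactone keto ester (9R,10R,11S,12R,13R,20S) | CC[C@H]1[C@@H]2OC(=O)[C@H](C)[C@@H]2c2cc(C(=O)C[C@H](C)C(=O)OC)n3c2[C@@H]1CCCC3 | intermediate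
18 | (18R)-hydroxy ester of 17 | CC[C@H]1[C@@H]2OC(=O)[C@H](C)[C@@H]2c2cc([C@H](O)C[C@H](C)C(=O)OC)n3c2[C@@H]1CCCC3 | intermediate (not isolated)
19 | CNP0232452.4 (9R,10R,11S,12R,13R,18R,20S) | CC[C@H]1[C@@H]2OC(=O)[C@H](C)[C@@H]2c2cc([C@H]3C[C@H](C)C(=O)O3)n3c2[C@@H]1CCCC3 | target

Total step count: 11. Longest linear sequence: 10 steps (steps 1–5 and 7–11); step 6 is a one-step side branch.

Steps most likely to fail

Step 3. The weakly nucleophilic N-alkylpyrrole may close the seven-membered ring more slowly than it oligomerises, and the enantioselectivity may be low. The fallback sets out from 1 and comes back at 6, building the ring by acylation and setting C9 by hydride delivery. Pyrrole 1 is N-alkylated with ethyl 5-bromopentanoate (KOH, DMSO) to ethyl 5-(1H-pyrrol-1-yl)pentanoate F1, which is saponified (NaOH, aqueous EtOH) to 5-(1H-pyrrol-1-yl)pentanoic acid F2. Cyclising Friedel–Crafts acylation (polyphosphoric acid, 90 °C) gives 5,6,7,8-tetrahydro-9H-pyrrolo[1,2-a]azepin-9-one F3. Peterson olefination (ethyl trimethylsilylacetate, LiN(i-Pr)2, THF, −78 to 20 °C) gives ethyl (2E)-2-(5,6,7,8-tetrahydro-9H-pyrrolo[1,2-a]azepin-9-ylidene)acetate F4, and i-Bu2AlH reduction gives (2E)-2-(5,6,7,8-tetrahydro-9H-pyrrolo[1,2-a]azepin-9-ylidene)ethan-1-ol F5. Methyl chloroformate and pyridine give methyl (2E)-2-(5,6,7,8-tetrahydro-9H-pyrrolo[1,2-a]azepin-9-ylidene)ethyl carbonate F6. Enantioselective formate hydrogenolysis (Pd2(dba)3, a chiral MOP-type monophosphine, HCO2H, 1,8-bis(dimethylamino)naphthalene, dioxane, 20 °C) delivers hydride to the substituted allyl terminus C9 and leaves the terminal vinyl group, giving 6.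

Step 9. The ambident dienolate may be alkylated at C13 or at oxygen, the allylpalladium intermediate may lose a β-hydride from C9 to give a diene, or the C10/C11 diastereoselection may be poor. The fallback sets out from 15 and comes back at 16 with the polarity of both carbons inverted. Soft enolisation of 15 (i-Pr3SiOTf, Et3N, CH2Cl2, −78 °C) gives the 2-(triisopropylsilyloxy)furan F7. Oxidation with dimethyldioxirane (acetone, −78 °C) gives the 5-hydroxybutenolide F8, a masked C11 aldehyde formed as both C11 epimers. Umpolung allylation (Pd(PPh3)4, Et2Zn, THF, 20 °C; then aqueous citric acid) turns the allylic carbonate into an allylzinc, which adds through its γ-carbon C10 to the ring-opened aldehyde C11 via a chair transition state (vinyl and alkoxide trans). The C11 alkoxide relactonises onto the Z-carboxylate and gives 16.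

Step 11. Hydride transfer to the vinylogous-amide carbonyl may be slow, the pyrrolyl carbinol may be over-reduced to a methylene group through an azafulvenium ion, or facial selectivity may be low. The fallback sets out from 17 and comes back at 19, replacing reagent control by separation and recycling. Luche reduction (NaBH4, CeCl3·7H2O, MeOH, −40 °C) gives 18 together with its (18S)-hydroxy ester F9. Lactonisation as in step 11 gives 19 and its 18-epimer F10, which are separated by chromatography. F10 is recycled by acid-catalysed equilibration at C18 (camphorsulfonic acid 5 mol %, CH2Cl2, 0 °C; reversible ionisation of the pyrrolylic C–O bond and reclosure) and renewed separation. The trans lactone 19 may be the minor component at equilibrium, so several cycles may be needed.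

Further compounds
F1 | step 3 | ethyl 5-(1H-pyrrol-1-yl)pentanoate | CCOC(=O)CCCCn1cccc1
F2 | step 3 | 5-(1H-pyrrol-1-yl)pentanoic acid | OC(=O)CCCCn1cccc1
F3 | step 3 | 5,6,7,8-tetrahydro-9H-pyrrolo[1,2-a]azepin-9-one | O=C1CCCCn2cccc21
F4 | step 3 | ethyl (2E)-2-(5,6,7,8-tetrahydro-9H-pyrrolo[1,2-a]azepin-9-ylidene)acetate | CCOC(=O)/C=C1\CCCCn2cccc21
F5 | step 3 | (2E)-2-(5,6,7,8-tetrahydro-9H-pyrrolo[1,2-a]azepin-9-ylidene)ethan-1-ol | OC/C=C1\CCCCn2cccc21
F6 | step 3 | methyl (2E)-2-(5,6,7,8-tetrahydro-9H-pyrrolo[1,2-a]azepin-9-ylidene)ethyl carbonate | COC(=O)OC/C=C1\CCCCn2cccc21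
F7 | step 9 | 2-(triisopropylsilyloxy)furan derived from 15 | COC(=O)OC/C=C/[C@H]1CCCCn2c(C(=O)C[C@H](C)C(=O)OC)cc(-c3coc(O[Si](C(C)C)(C(C)C)C(C)C)c3C)c21
F8 | step 9 | 5-hydroxybutenolide derived from 15 (both C11 epimers) | COC(=O)OC/C=C/[C@H]1CCCCn2c(C(=O)C[C@H](C)C(=O)OC)cc(C3=C(C)C(=O)OC3O)c21
F9 | step 11 | (18S)-hydroxy ester, C18 epimer of 18 | CC[C@H]1[C@@H]2OC(=O)[C@H](C)[C@@H]2c2cc([C@@H](O)C[C@H](C)C(=O)OC)n3c2[C@@H]1CCCC3
F10 | step 11 | 18-epimer of 19 | CC[C@H]1[C@@H]2OC(=O)[C@H](C)[C@@H]2c2cc([C@@H]3C[C@H](C)C(=O)O3)n3c2[C@@H]1CCCC3
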